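## Retrosynthetic overview

- The CH2 bridge is cut last: the C7–H of an acylphloroglucinol dihydrobenzofuran, a 4-hydroxy-2-pyranone and a one-carbon iminium salt are joined by a Mannich/Michael sequence.
- The isopropenyl group comes from a C2 ester (double methyl addition, then dehydration).
- The dihydrofuran ring is closed at O1–C2 by an intramolecular Mitsunobu reaction with inversion of an (S)-aryl-lactate, whose stereocentre is bought as L-malic acid.
- The aryl–CH2 bond is made by a light-driven decarboxylative C–H alkylation of phlorisobutyrophenone with the L-malic-acid-derived redox-active ester.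
- Ring order: the aromatic ring is bought and acylated first, the dihydrofuran ring is closed in the third step, and the separately made pyranone ring is attached last.

Assumption: compound 4, the acetonide of natural L-malic acid, is bought as such; benzofuran numbering (O1, C2, C3, C3a, C4 to C7, C7a) is used throughout.

## Route

Step 1
Reactants: 1 phloroglucinol (benzene-1,3,5-triol); 2 2-methylpropanoyl chloride
Product: 3 2-methyl-1-(2,4,6-trihydroxyphenyl)propan-1-one (phlorisobutyrophenone)
Conditions: AlCl3 (4 equiv), PhNO2, rt → 65 °C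
Reagents that add atoms: none
Why: Friedel–Crafts acylation of the symmetric, very nucleophilic triphenol; the chelated ketone deactivates the ring against a second acylation, and no stereocentre is involved.

Step 2
Reactants: 3 2-methyl-1-(2,4,6-trihydroxyphenyl)propan-1-one; 4 2-[(4S)-2,2-dimethyl-5-oxo-1,3-dioxolan-4-yl]acetic acid
Product: 7 methyl (2S)-2-hydroxy-3-[2,4,6-trihydroxy-3-(2-methylpropanoyl)phenyl]propanoate, via phthalimidyl ester 5 (not isolated), via dioxolanone adduct 6 (not isolated)
Conditions: 4, N-hydroxyphthalimide, N,N'-diisopropylcarbodiimide (DIC), DMAP (cat.), CH2Cl2, rt; then 3 (3 equiv), 2-tert-butyl-1,1,3,3-tetramethylguanidine (BTMG, 3 equiv), degassed DMA, 427 nm LEDs, 0 °C; then MeOH, rt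
Reagents that add atoms: methanol, CO
Why: Proposed new method: the electron-rich phenolate of 3 and the N-acyloxyphthalimide 5 should form a coloured electron donor–acceptor pair whose excitation with visible light transfers one electron; 5 then loses phthalimide anion and CO2 to give a primary alkyl radical, which is trapped at the ring carbon flanked by two oxygens (in-cage recombination with the phenoxyl radical, or addition to the phenolate followed by chain electron transfer to 5), and the dienone tautomerises back to the phenol; the stereocentre bought with 4 sits next to the radical carbon, not at it, and is untouched there and in the base-mediated methanolysis of the dioxolanone (or of any aryl lactone formed from it) that ends the step; the closest known reaction types are photochemical decarboxylative alkylations through donor–acceptor complexes of N-acyloxyphthalimides with electron-rich donors (thiolates, iodide–phosphine, dihydropyridines) and the photostimulated radical-chain C-alkylation of aryloxide anions, neither shown for a polyphenol ketone or for this oxygenated chiral radical.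

Step 3
Reactants: 7 methyl (2S)-2-hydroxy-3-[2,4,6-trihydroxy-3-(2-methylpropanoyl)phenyl]propanoate
Product: 8 methyl (2R)-4,6-dihydroxy-5-(2-methylpropanoyl)-2,3-dihydro-1-benzofuran-2-carboxylate
Conditions: PPh3, DIAD, THF (0.02 M), 0 °C → rt
Reagents that add atoms: none
Why: Intramolecular Mitsunobu etherification; the phenol para to the ketone is the most acidic and is not hydrogen-bonded to the carbonyl, so it displaces the activated α-hydroxy ester oxygen in a 5-exo SN2 reaction with inversion, turning the (S) centre of 7 into the (R) centre at C2.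

Step 4
Reactants: 8 methyl (2R)-4,6-dihydroxy-5-(2-methylpropanoyl)-2,3-dihydro-1-benzofuran-2-carboxylate
Product: 9 1-[(2R)-4,6-dihydroxy-2-(2-hydroxypropan-2-yl)-2,3-dihydro-1-benzofuran-5-yl]-2-methylpropan-1-one
Conditions: MeMgBr (6 equiv), THF, −40 → 0 °C
Reagents that add atoms: methylmagnesium bromide, C[Mg]Br
Why: Double Grignard addition to the ester; the first two equivalents form the bis-phenoxide, which leaves the hindered, chelated aryl isopropyl ketone inert, and fast addition at low temperature keeps the α-aryloxy stereocentre intact.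

Step 5
Reactants: 9 1-[(2R)-4,6-dihydroxy-2-(2-hydroxypropan-2-yl)-2,3-dihydro-1-benzofuran-5-yl]-2-methylpropan-1-one
Product: 10 1-[(2R)-4,6-dihydroxy-2-(prop-1-en-2-yl)-2,3-dihydro-1-benzofuran-5-yl]-2-methylpropan-1-one
Conditions: SOCl2, pyridine, CH2Cl2, −20 °C
Reagents that add atoms: none
Why: Dehydration of the tertiary alcohol through its chlorosulfite (pyridine-mediated E2), the usual way from 2-(2-hydroxypropan-2-yl)dihydrobenzofurans to 2-isopropenyl ones; six methyl hydrogens compete with one inductively deactivated C2–H, aryl chlorosulfites at the phenols hydrolyse on work-up, and C2 is not touched.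

Step 6
Reactants: 11 methyl 3-oxopentanoate; 12 N-methoxy-N-methylpropanamide
Product: 14 6-ethyl-4-hydroxy-5-methyl-2H-pyran-2-one, via triketo ester 13 (not isolated)
Conditions: NaH then n-BuLi, THF, 0 °C; 12, −78 → 0 °C; then DBU, PhMe, 110 °C on the crude material
Reagents that add atoms: none
Why: γ-Acylation of the β-keto ester dianion with a Weinreb amide (Huckin–Weiler type; the chelated tetrahedral intermediate prevents over-addition), then base-promoted enol lactonisation to the 4-hydroxy-2-pyranone; no stereocentre.

Step 7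
Reactants: 10 1-[(2R)-4,6-dihydroxy-2-(prop-1-en-2-yl)-2,3-dihydro-1-benzofuran-5-yl]-2-methylpropan-1-one; 14 6-ethyl-4-hydroxy-5-methyl-2H-pyran-2-one
Product: 17 3-[[(2R)-4,6-dihydroxy-5-(2-methylpropanoyl)-2-(prop-1-en-2-yl)-2,3-dihydro-1-benzofuran-7-yl]methyl]-6-ethyl-4-hydroxy-5-methyl-2H-pyran-2-one, via Mannich base 15 (not isolated), via pyranone methide 16 (not isolated)
Conditions: 14, N,N-dimethylmethyleneiminium iodide (Me2N=CH2+ I−), MeCN, rt, 1 h; then 10, 60 °C
Reagents that add atoms: N,N-dimethylmethyleneiminium iodide, C=[N+](C)C.[I-]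
Why: Mannich reaction of the pyranone at C3, loss of dimethylamine to the pyranone methide, and Friedel–Crafts-type Michael addition of the only free aromatic CH of 10 (C7), a sequence established for arzanol-type phloroglucinol–pyranone heterodimers; the conditions are mild and near neutral, so the isopropenyl group and C2 are unaffected.

## Compound list

1 | phloroglucinol (benzene-1,3,5-triol) | Oc1cc(O)cc(O)c1 | starting material
2 | 2-methylpropanoyl chloride | CC(C)C(=O)Cl | starting material
3 | 2-methyl-1-(2,4,6-trihydroxyphenyl)propan-1-one | CC(C)C(=O)c1c(O)cc(O)cc1O | intermediate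
4 | 2-[(4S)-2,2-dimethyl-5-oxo-1,3-dioxolan-4-yl]acetic acid (L-malic acid acetonide) | O=C(O)C[C@@H]1OC(C)(C)OC1=O | starting material
5 | 1,3-dioxoisoindolin-2-yl 2-[(4S)-2,2-dimethyl-5-oxo-1,3-dioxolan-4-yl]acetate | O=C(C[C@@H]1OC(C)(C)OC1=O)ON1C(=O)c2ccccc2C1=O | intermediate
6 | (5S)-2,2-dimethyl-5-[[2,4,6-trihydroxy-3-(2-methylpropanoyl)phenyl]methyl]-1,3-dioxolan-4-one | CC(C)C(=O)c1c(O)cc(O)c(C[C@@H]2OC(C)(C)OC2=O)c1O | intermediate
7 | methyl (2S)-2-hydroxy-3-[2,4,6-trihydroxy-3-(2-methylpropanoyl)phenyl]propanoate | COC(=O)[C@@H](O)Cc1c(O)cc(O)c(C(=O)C(C)C)c1O | intermediate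
8 | methyl (2R)-4,6-dihydroxy-5-(2-methylpropanoyl)-2,3-dihydro-1-benzofuran-2-carboxylate | COC(=O)[C@H]1Cc2c(O)c(C(=O)C(C)C)c(O)cc2O1 | intermediate
9 | 1-[(2R)-4,6-dihydroxy-2-(2-hydroxypropan-2-yl)-2,3-dihydro-1-benzofuran-5-yl]-2-methylpropan-1-one | CC(C)(O)[C@H]1Cc2c(O)c(C(=O)C(C)C)c(O)cc2O1 | intermediate
10 | 1-[(2R)-4,6-dihydroxy-2-(prop-1-en-2-yl)-2,3-dihydro-1-benzofuran-5-yl]-2-methylpropan-1-one | C=C(C)[C@H]1Cc2c(O)c(C(=O)C(C)C)c(O)cc2O1 | intermediate
11 | methyl 3-oxopentanoate | CCC(=O)CC(=O)OC | starting material
12 | N-methoxy-N-methylpropanamide | CCC(=O)N(C)OC | starting material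
13 | methyl 4-methyl-3,5-dioxoheptanoate (enolisable, no defined stereocentre) | CCC(=O)C(C)C(=O)CC(=O)OC | intermediate
14 | 6-ethyl-4-hydroxy-5-methyl-2H-pyran-2-one | CCc1oc(=O)cc(O)c1C | intermediate
15 | 3-[(dimethylamino)methyl]-6-ethyl-4-hydroxy-5-methyl-2H-pyran-2-one | CCc1oc(=O)c(CN(C)C)c(O)c1C | intermediate
16 | 6-ethyl-5-methyl-3-methylidene-2H-pyran-2,4(3H)-dione | C=C1C(=O)OC(CC)=C(C)C1=O | intermediate
17 | 3-[[(2R)-4,6-dihydroxy-5-(2-methylpropanoyl)-2-(prop-1-en-2-yl)-2,3-dihydro-1-benzofuran-7-yl]methyl]-6-ethyl-4-hydroxy-5-methyl-2H-pyran-2-one (CNP0206652.1) | C=C(C)[C@H]1Cc2c(O)c(C(=O)C(C)C)c(O)c(Cc3c(O)c(C)c(CC)oc3=O)c2O1 | target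

## Step count and risks

Total steps: 7. Longest linear sequence: 6 (steps 1, 2, 3, 4, 5, 7); step 6 is the side branch.

Three steps most likely to fail:

**Step 2 (the proposed light-driven C–C coupling).** Risks are O-acylation of the phenolate by 5, coupling at oxygen or at the acyl-bearing carbon, and double alkylation (hence the excess of 3). The fallback uses known chemistry only, sets out from 1 and comes back to the route at 7. Phloroglucinol 1 is treated with MOMCl and i-Pr2NEt to give 1,3,5-tris(methoxymethoxy)benzene F1. Lithiation between two MOM ethers (n-BuLi, THF, 0 °C), transmetalation (MgBr2·OEt2, then CuI cat.) and opening of purchased methyl (2S)-oxirane-2-carboxylate at its CH2 carbon give methyl (2S)-2-hydroxy-3-[2,4,6-tris(methoxymethoxy)phenyl]propanoate F2. HCl in MeOH removes the MOM groups to give methyl (2S)-2-hydroxy-3-(2,4,6-trihydroxyphenyl)propanoate F3. A Hoesch acylation (isobutyronitrile, ZnCl2, HCl, Et2O, then aqueous hydrolysis) puts the 2-methylpropanoyl group on one of the two equivalent ring CH positions and delivers 7.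

**Step 3 (Mitsunobu ring closure).** Risks are lactonisation of the methyl ester onto a flanking phenol (a 3-hydroxy-dihydrocoumarin) and closure through the chelated phenol. The fallback sets out from 7 and comes back at 9, removing the ester before the ring is closed. Excess MeMgBr converts 7 into 1-[3-[(2S)-2,3-dihydroxy-3-methylbutyl]-2,4,6-trihydroxyphenyl]-2-methylpropan-1-one F4, which cannot lactonise. Mitsunobu cyclodehydration of this phenol diol (PPh3, DIAD, THF) by direct 5-exo displacement at the secondary carbinol gives 9. The stereochemical course (inversion rather than retention through an epoxide) would have to be confirmed by correlation before going on.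

**Step 5 (dehydration).** Risks are elimination towards C2 (an enol ether that isomerises to the 2-isopropylbenzofuran), tertiary chloride formation, and reaction of SOCl2 with the electron-rich ring. The fallback sets out from 8, replaces steps 4 and 5, and comes back at 10 by olefination instead of elimination. LiCH2SiMe3 (excess, THF, −78 °C) adds once to the ester and gives 1-[(2R)-4,6-dihydroxy-2-[2-(trimethylsilyl)acetyl]-2,3-dihydro-1-benzofuran-5-yl]-2-methylpropan-1-one F5 as its enolate. Methanol then removes the silyl group to give 1-[(2R)-2-acetyl-4,6-dihydroxy-2,3-dihydro-1-benzofuran-5-yl]-2-methylpropan-1-one F6. Non-basic Takai–Lombardo methylenation (Zn, CH2Br2, TiCl4, THF, 0 °C) of the unhindered methyl ketone gives 10 without enolising C2.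

Further compounds
F1 | step 2 | 1,3,5-tris(methoxymethoxy)benzene | COCOc1cc(OCOC)cc(OCOC)c1
F2 | step 2 | methyl (2S)-2-hydroxy-3-[2,4,6-tris(methoxymethoxy)phenyl]propanoate | COC(=O)[C@@H](O)Cc1c(OCOC)cc(OCOC)cc1OCOC
F3 | step 2 | methyl (2S)-2-hydroxy-3-(2,4,6-trihydroxyphenyl)propanoate | COC(=O)[C@@H](O)Cc1c(O)cc(O)cc1O
F4 | step 3 | 1-[3-[(2S)-2,3-dihydroxy-3-methylbutyl]-2,4,6-trihydroxyphenyl]-2-methylpropan-1-one | CC(C)C(=O)c1c(O)cc(O)c(C[C@H](O)C(C)(C)O)c1O
F5 | step 5 | 1-[(2R)-4,6-dihydroxy-2-[2-(trimethylsilyl)acetyl]-2,3-dihydro-1-benzofuran-5-yl]-2-methylpropan-1-one | C[Si](C)(C)CC(=O)[C@H]1Cc2c(O)c(C(=O)C(C)C)c(O)cc2O1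
F6 | step 5 | 1-[(2R)-2-acetyl-4,6-dihydroxy-2,3-dihydro-1-benzofuran-5-yl]-2-methylpropan-1-one | CC(=O)[C@H]1Cc2c(O)c(C(=O)C(C)C)c(O)cc2O1
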